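**Retrosynthetic overview**
1. The target is (3R)-8-hydroxy-6-methoxy-3-(6-oxoundecyl)-3,4-dihydroisocoumarin. The 8-OH is unveiled last from the 6,8-dimethyl ether by chelation-controlled demethylation, and the side-chain ketone travels as a dioxolane.
2. Key disconnections: C1'–C2' of the side chain (joining the aryl half to the C10 keto chain) and C3–C4. Both bonds form in one nickel-catalysed conjunctive coupling of a benzyl(vinyl)boron ate complex with the C10 alkyl iodide; boron is a temporary tether between C4 and the C3=C1' vinyl unit, and C3–O then arises from C3–B.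
3. Enabling feature: C3 of the lactone ring is a secondary C–O stereocentre flanked by two methylene carbons (benzylic C4 and side-chain C1') and lies δ to the C1 ester carbonyl on the aromatic ring. It can therefore be the boron-bearing carbon of a vinyl group that receives the ester-acidified benzylic C4 by 1,2-shift, takes the chain at C1', and closes the lactone (O2–C1) after C–B oxidation.
4. Ring order: the aromatic ring is bought (an orsellinate); the δ-lactone is the only ring formed, in the work-up of the key step.
5. The C10 iodide comes from 5-bromopentanoyl chloride and pentylmagnesium bromide, followed by ketalisation and Finkelstein exchange.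

Key step: step 4

Remark: methyl 2,4-dimethoxy-6-methylbenzoate is taken as a purchasable orsellinate derivative (otherwise one step from methyl orsellinate with Me2SO4/K2CO3). Locants C1–C8a refer to the isochroman-1-one core; C1', C2' … are the side-chain carbons counted from C3. The Pybox antipode that gives the 3R product is to be fixed in a test run with assignment of the configuration.

**Step 1**
Reactants: 1 5-bromopentanoyl chloride; 2 pentylmagnesium bromide
Product: 3 1-bromodecan-5-one
Conditions: Fe(acac)3 (3 mol %), THF, −78 °C
Reagents that add atoms: none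
Why: Iron-catalysed cross-coupling (acylation) of the Grignard reagent with the acid chloride is much faster at −78 °C than addition to the ketone formed or reaction at the primary bromide, so the bromo ketone should be obtained without over-addition.

**Step 2**
Reactants: 3 1-bromodecan-5-one
Product: 4 2-(4-bromobutyl)-2-pentyl-1,3-dioxolane
Conditions: HOCH2CH2OH, p-TsOH·H2O (cat.), toluene, reflux, Dean–Stark
Reagents that add atoms: ethylene glycol, OCCO
Why: Acid-catalysed ketalisation with azeotropic removal of water masks the ketone as a 1,3-dioxolane, which is inert to the organolithium, borate and nickel species of step 4; the primary bromide is untouched.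

**Step 3**
Reactants: 4 2-(4-bromobutyl)-2-pentyl-1,3-dioxolane
Product: 5 2-(4-iodobutyl)-2-pentyl-1,3-dioxolane
Conditions: NaI, NaHCO3 (trace), acetone, reflux
Reagents that add atoms: sodium iodide, [Na+].[I-]
Why: Finkelstein reaction (SN2 halide exchange) driven by precipitation of sodium bromide in acetone gives the primary iodide needed for oxidative addition to nickel; the ketal is stable under these neutral conditions.

**Step 4**
Reactants: 6 methyl 2,4-dimethoxy-6-methylbenzoate; 7 4,4,5,5-tetramethyl-2-vinyl-1,3,2-dioxaborolane (vinylboronic acid pinacol ester); 5 2-(4-iodobutyl)-2-pentyl-1,3-dioxolane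
Product: 13 (3R)-6,8-dimethoxy-3-(6-oxoundecyl)-3,4-dihydro-1H-isochromen-1-one, via benzylic lithium species 8 (not isolated), via vinylboron ate complex 9 (not isolated), via secondary boronic ester 10 (not isolated), via hydroxy ester 11 (not isolated), via lactone ketal 12 (not isolated)
Conditions: LDA (1.0 equiv), THF, −78 °C; 7, −78 → 0 °C; volatiles removed; then 5, NiBr2·glyme (10 mol %), chiral Pybox ligand (12 mol %), THF/DMSO, rt; then 3 M NaOH, 30% H2O2, 0 °C → rt; Na2S2O3; then 2 M HCl, THF, rt
Reagents that add atoms: hydrogen peroxide, OO; water, O
Why: Proposed new method: lateral lithiation of 6 (benzylic C–H acidified by the ortho ester) gives 8, which adds to the boron atom of 7 to give ate complex 9; an alkylnickel species formed from iodide 5 and the Pybox-ligated low-valent nickel then binds the vinyl group of 9 and induces a 1,2-metallate shift in which the benzylic carbon moves from boron to the boron-bearing vinyl carbon (C4–C3 bond) while the terminal vinyl carbon binds to nickel, and C(sp3)–C(sp3) reductive elimination closes the C1'–C2' bond to give 10. The closest known reaction type is the nickel-catalysed enantioselective conjunctive cross-coupling of alkyl- or aryl(vinyl)boron pinacolate complexes with unactivated primary alkyl iodides, and the new element is the migrating group, a benzylic carbon that carries an ortho ester and is made from a toluate anion. The C3 stereocentre is set in the metallate shift by the chiral ligand on nickel, which selects the face of the vinyl group, and it is carried with retention through the stereospecific oxidation of the C–B bond to the C–O bond of 11. The only ring closed is the δ-lactone, by 6-exo-trig attack of the C3 oxygen on the ortho ester carbonyl (acyl substitution with loss of methanol) to give 12, and the final acid stage completes this closure and hydrolyses the dioxolane to give 13. The step needs the metallate shift to be faster than direct transfer of the benzyl or vinyl group from boron to nickel and than β-hydride elimination of the alkylnickel intermediates, which the pinacolato group on boron and the tridentate ligand on nickel are meant to secure; the regiochemistry is fixed because boron sits on the internal vinyl carbon, and the ester, flanked by two ortho substituents, should survive the organolithium stage.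

**Step 5**
Reactants: 13 (3R)-6,8-dimethoxy-3-(6-oxoundecyl)-3,4-dihydro-1H-isochromen-1-one
Product: 14 (3R)-8-hydroxy-6-methoxy-3-(6-oxoundecyl)-3,4-dihydro-1H-isochromen-1-one (target)
Conditions: BCl3 (1 M in CH2Cl2), CH2Cl2, −78 → 0 °C; aq. NaHCO3 work-up
Reagents that add atoms: none
Why: Chelation-controlled Lewis-acid ether cleavage: BCl3 is bound between the lactone carbonyl oxygen and the peri 8-methoxy oxygen, so only this methyl group is removed as chloromethane, while the 6-methoxy group, the lactone, the ketone and the C3 stereocentre (not involved) should remain.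

**Compound list**
1 | 5-bromopentanoyl chloride | O=C(Cl)CCCCBr | starting material
2 | pentylmagnesium bromide | CCCCC[Mg]Br | starting material
3 | 1-bromodecan-5-one | CCCCCC(=O)CCCCBr | intermediate
4 | 2-(4-bromobutyl)-2-pentyl-1,3-dioxolane | CCCCCC1(CCCCBr)OCCO1 | intermediate
5 | 2-(4-iodobutyl)-2-pentyl-1,3-dioxolane | CCCCCC1(CCCCI)OCCO1 | intermediate
6 | methyl 2,4-dimethoxy-6-methylbenzoate | COC(=O)c1c(C)cc(OC)cc1OC | starting material
7 | 4,4,5,5-tetramethyl-2-vinyl-1,3,2-dioxaborolane | C=CB1OC(C)(C)C(C)(C)O1 | starting material
8 | [3,5-dimethoxy-2-(methoxycarbonyl)benzyl]lithium | [Li]Cc1cc(OC)cc(OC)c1C(=O)OC | intermediate (not isolated)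
9 | lithium [3,5-dimethoxy-2-(methoxycarbonyl)benzyl](pinacolato)(vinyl)borate | [Li+].C=C[B-]1(Cc2cc(OC)cc(OC)c2C(=O)OC)OC(C)(C)C(C)(C)O1 | intermediate (not isolated)
10 | methyl 2,4-dimethoxy-6-[(2R)-7-(2-pentyl-1,3-dioxolan-2-yl)-2-(4,4,5,5-tetramethyl-1,3,2-dioxaborolan-2-yl)heptyl]benzoate | CCCCCC1(OCCO1)CCCCC[C@@H](B2OC(C)(C)C(C)(C)O2)Cc3cc(OC)cc(OC)c3C(=O)OC | intermediate (not isolated)
11 | methyl 2-[(2R)-2-hydroxy-7-(2-pentyl-1,3-dioxolan-2-yl)heptyl]-4,6-dimethoxybenzoate | CCCCCC1(OCCO1)CCCCC[C@@H](O)Cc2cc(OC)cc(OC)c2C(=O)OC | intermediate (not isolated)
12 | (3R)-6,8-dimethoxy-3-[5-(2-pentyl-1,3-dioxolan-2-yl)pentyl]-3,4-dihydro-1H-isochromen-1-one | CCCCCC1(OCCO1)CCCCC[C@@H]2Cc3cc(OC)cc(OC)c3C(=O)O2 | intermediate (not isolated)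
13 | (3R)-6,8-dimethoxy-3-(6-oxoundecyl)-3,4-dihydro-1H-isochromen-1-one | CCCCCC(=O)CCCCC[C@@H]1Cc2cc(OC)cc(OC)c2C(=O)O1 | intermediate
14 | (3R)-8-hydroxy-6-methoxy-3-(6-oxoundecyl)-3,4-dihydro-1H-isochromen-1-one | CCCCCC(=O)CCCCC[C@@H]1Cc2cc(OC)cc(O)c2C(=O)O1 | target

**Total step count:** 5
**Longest linear sequence:** 5 steps (1 → 2 → 3 → 4 → 5)

**Steps most likely to fail**

Step 4 (carries the label). What may go wrong: the benzyl or vinyl group may pass directly from boron to nickel instead of undergoing the metallate shift, the ate complex may fall back to the stabilised benzylic anion, and facial control by the ligand may be insufficient for this migrating group. The fallback uses known chemistry, sets out from 6 and 4 and comes back at 12. Wohl–Ziegler bromination of 6 (NBS, AIBN, PhCF3, reflux) should give methyl 2-(bromomethyl)-4,6-dimethoxybenzoate F1. Stille coupling with tributyl(vinyl)stannane (Pd(PPh3)4, toluene, 90 °C) should give methyl 2,4-dimethoxy-6-(prop-2-en-1-yl)benzoate F2. Epoxidation (mCPBA, NaHCO3, CH2Cl2) should give racemic methyl 2,4-dimethoxy-6-(oxiran-2-ylmethyl)benzoate F3. Hydrolytic kinetic resolution with (S,S)-(salen)Co(III)OAc and 0.55 equiv of water should leave methyl 2,4-dimethoxy-6-{[(2S)-oxiran-2-yl]methyl}benzoate F4. Bromide 4 is converted with magnesium in THF into [4-(2-pentyl-1,3-dioxolan-2-yl)butyl]magnesium bromide F5. Under CuI catalysis at −30 °C, F5 should open F4 at the terminal epoxide carbon, making the same C1'–C2' bond by SN2 opening with the stereocentre untouched. The alkoxide of 11 so formed should close onto the ester on warming to give 12, which is hydrolysed to 13 with 2 M HCl in THF as in the last stage of step 4.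

Step 1. What may go wrong: over-addition of the Grignard reagent to the ketone as it forms, and halogen–metal exchange or coupling at the primary bromide. The fallback sets out from 1 and comes back at 3. Compound 1 with N,O-dimethylhydroxylamine hydrochloride and pyridine in CH2Cl2 at 0 °C should give 5-bromo-N-methoxy-N-methylpentanamide F6. Addition of 2 in THF at 0 °C then stops at the chelated tetrahedral intermediate, which should release 3 only on acidic work-up.

Step 5. What may go wrong: cleavage of the wrong methyl ether or of both, or Lewis-acid-induced enolisation and condensation at the side-chain ketone. The fallback sets out from 13 and comes back at 14. Exhaustive demethylation with excess BBr3 (CH2Cl2, −78 °C → rt) should give (3R)-6,8-dihydroxy-3-(6-oxoundecyl)-3,4-dihydro-1H-isochromen-1-one F7. Mono-methylation with MeI (1 equiv) and K2CO3 in acetone should then take place at the free 6-OH, because the 8-OH is held in a hydrogen bond to the lactone carbonyl, to give 14.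

**Further compounds**
F1 | step 4 | methyl 2-(bromomethyl)-4,6-dimethoxybenzoate | COC(=O)c1c(CBr)cc(OC)cc1OC
F2 | step 4 | methyl 2,4-dimethoxy-6-(prop-2-en-1-yl)benzoate | COC(=O)c1c(CC=C)cc(OC)cc1OC
F3 | step 4 | methyl 2,4-dimethoxy-6-(oxiran-2-ylmethyl)benzoate (racemic) | COC(=O)c1c(CC2CO2)cc(OC)cc1OC
F4 | step 4 | methyl 2,4-dimethoxy-6-{[(2S)-oxiran-2-yl]methyl}benzoate | C1[C@@H](O1)Cc2cc(OC)cc(OC)c2C(=O)OC
F5 | step 4 | [4-(2-pentyl-1,3-dioxolan-2-yl)butyl]magnesium bromide | CCCCCC1(CCCC[Mg]Br)OCCO1
F6 | step 1 | 5-bromo-N-methoxy-N-methylpentanamide | CON(C)C(=O)CCCCBr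
F7 | step 5 | (3R)-6,8-dihydroxy-3-(6-oxoundecyl)-3,4-dihydro-1H-isochromen-1-one | CCCCCC(=O)CCCCC[C@@H]1Cc2cc(O)cc(O)c2C(=O)O1
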